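# Proposed synthesis of CNP0263298.4 by pinacol macrocyclisation of a seco keto-aldehyde lactone

Remark on numbering: carbons carry cembrane numbers throughout (C1 = ring CH bearing C15; C4 = lactone C–O carbon; C5 = CHOH; C8=C9 = Z-alkene; C12/C13 = diol; C16 = lactone carbonyl; C17 = exocyclic CH2; C18, C19, C20 = methyls on C4, C8, C12).

Remark on the diene: the 1,5-dimethyl isomer of dimethylcyclooctadiene is assumed; the 1,6-isomer present in technical material is removed beforehand or its cleavage product is separated after step 7.

Remark on C15: compounds 24–27 are drawn as the 15R epimer (aminomethyl group trans to the C14 branch); the other epimer would serve equally, since C15 becomes sp2 again in step 20.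

## Analysis of the target

The target is a 14-membered carbocycle (C1–C14) bridged between C1 and C4 by a seven-membered α-methylene lactone (C1, C15, C16, O, C4, C3, C2). It carries five stereocentres, 1S, 4S, 5R, 12R and 13S, and one Z-trisubstituted alkene (C8=C9). The centres fall into two vicinal pairs, each a tertiary carbinol bearing a methyl group next to a secondary carbinol: C4/C5 and C12/C13. Both pairs are erythro, that is, the two oxygens are anti in the extended chain and cis on the ring drawing. C1 stands alone, 1,4 to C4 across the lactone and 1,3 to C13. The sensitive groups are the α-methylene lactone (a Michael acceptor and a radical acceptor), the tertiary alkyl ester linkage at C4 and the free triol. The main difficulty is that C4 and C12 each carry a CH3 and a CH2 substituent, so neither can be set by plain facial discrimination at a methyl ketone. The strategy rests on the C12–C13 diol lying inside the 14-membered ring. Cutting that bond leaves a seco keto-aldehyde made of two ten-carbon terpene-type pieces (C13–C14–C1(C15–C17)–C2–C3–C4–C18 and C5–C12 with C19 and C20).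

## Retrosynthetic reasoning

**28 to 26 (C15=C17 masked).** The exocyclic methylene is taken back to its dimethylamine adduct 26. This is needed because a ketyl at C13 would otherwise close a five-membered ring onto C17. Going forward, quaternisation and elimination must restore the alkene without touching the triol.

**26 to 25 (C12–C13).** The diol bond is cut to give the keto-aldehyde 25. This is the only C–C bond in the ring whose two ends are both oxygenated, so a single reductive coupling builds the ring, one skeletal bond and two stereocentres at once. The forward reaction must favour ring closure over intermolecular coupling and give the 12R,13S pair.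

**25 to 24 to 22 + 23 (masks).** The two carbonyls of 25 are carried as dioxolanes and the C5 hydroxyl as a silyl ether in 24, all released by one acid treatment. 24 is the conjugate adduct of dimethylamine (23) and the methylene lactone 22. Adding the amine before the aldehyde is freed avoids condensation of a secondary amine with it.

**22 to 20 (O4–C16).** The lactone is opened at the ester bond to the hydroxy acid 20. All seven ring atoms already lie on one chain, so no other bond of the small ring offers a simpler closure. The forward step must acylate a tertiary hydroxyl, which is why C5 is silylated and the reaction is run as a high-dilution lactonisation.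

**20 to 18 to 17 to 16 to 15 (C4 from C5).** The C4 carbinol is traced to the trisubstituted 3,4-epoxide 16 (hydride at C3), and this to the (E)-allylic alcohol 15 by hydroxyl-directed epoxidation. With a C3=C4 alkene bearing the C18 methyl, the erythro preference of the directed epoxidation puts the C4 oxygen anti to the C5 oxygen, which is the 4S,5R pairing. The more obvious C4 nucleophile, a 2-metallated 1-alkene from a methyl ketone, is avoided. Directed epoxidation of its 2-methylene alcohol is erythro with respect to the epoxide CH2 and would give the C4 epimer after hydride opening. The same hydride step also frees the C16 alcohol of 18, which is then oxidised to the acid.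

**15 to 14 to 13 to 12 to 9 + 11 (C4–C5 and C5).** The two ten-carbon pieces are joined at C4–C5 by addition of the (E)-alkenyl unit of iodide 9 to the aldehyde of 11. A chromium-mediated addition is chosen because it leaves the C12 ketone of 11 alone. C5 forms without control in 12, so it is oxidised to enone 13 and reset by catalyst-controlled reduction. The C12 ketone is ketalised first (14) because that reduction and the later hydride step would otherwise reduce it.

**9 to 7 to 6 to 4 to 3 to 2 to 1 (left-hand piece).** The (E)-2-iodoalkene 9 comes from the methyl alkyne 7 by syn-hydrometallation. The ynal 6 has exactly the C13/C14/C1/C2/C3/C4/C18 chain and arises by fragmentation of the epoxy ketone 4. This leads back to (R)-carvone (1), whose stereocentre becomes C1 and whose isopropenyl group becomes C15–C17. The C16 oxygen is introduced first, by allylic chlorination (2) and pivalate displacement (3), while the only other alkene is the unreactive enone.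

**11 to 10 (right-hand piece).** Cleavage of one ring alkene of the diene 10 gives the C5 aldehyde and the C12 methyl ketone together. The second ring alkene becomes C8=C9 with its Z geometry fixed by the eight-membered ring.

## Alternatives that were turned down

**Alternative 1: closure of the lactone at C1–C15.**
- Disconnection and key step: the macrocyclic precursor A2 carries an acrylate on the C4 oxygen and a C13 ketone conjugated to a C14=C1 alkene. A nucleophilic trialkylphosphine adds to the acrylate, the C15 enolate attacks C1, and loss of the phosphine leaves the methylene lactone A1 (a transannular Rauhut–Currier reaction).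
- For it: the ester bond is made by acylating the tertiary alcohol with a small acyl group, which is easier than the lactonisation of step 16. The methylene group also appears without masking. On both points it is stronger than the chosen route.
- Against it: C1 would be created in a transannular seven-membered closure, governed only by ring conformation. Rauhut–Currier closures are dependable for five- and six-membered rings, not for seven. The 14-membered ring still needs its own macrocyclisation, and the C13 ketone of A1 must afterwards be reduced to 13S next to a centre with CH3 and CH2 substituents.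
- Comparison: the chosen route takes C1 from the chiral pool and makes the macrocycle and the diol in one step, so the ring is built once.

**Alternative 2: macrocyclisation at C4–C5.**
- Disconnection and key step: the open-chain enol triflate aldehyde A4 is treated with divalent chromium and a nickel co-catalyst. The alkenylchromium adds to the C5 aldehyde and closes the 14-membered ring as the allylic alcohol A3.
- For it: this type of ring closure is more dependable than a pinacol macrocyclisation, and the C12/C13 diol is set beforehand in an open chain and carried as an acetonide. On ring-closure reliability and on diol control it is stronger.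
- Against it: C5 is formed under macrocyclic control only. The product A3 is a 2-methylene alcohol, and its directed epoxidation and hydride opening lead to the C4 epimer for the reason given above, so C4 needs a corrective sequence. The lactone, the C16 oxidation and the methylene group all remain to be made on the macrocycle.
- Comparison: the chosen route settles C4 and C5 in the open chain with catalyst and alkene-geometry control, and needs only one operation after ring closure.

**Alternative 3: closure of the lactone at O–C4.**
- Disconnection and key step: the macrocyclic trans-4,5-epoxy acid A6 is treated with mild acid. The carboxyl oxygen opens the epoxide at C4 with inversion, giving the lactone and the C5 hydroxyl of A5.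
- For it: the tertiary C–O bond is made by an ionisation-assisted epoxide opening and not by acylation of a hindered alcohol. C4 and C5 are set together from alkene geometry. This is stronger than step 16 of the chosen route.
- Against it: the epoxide must be placed on C4=C5 and not on C8=C9, on one face, with no directing group; both alkenes are trisubstituted. The 14-membered ring needs a separate closure. Acid treatment of a cembrane epoxide invites transannular attack by C8=C9 and hydride shift, and the acetonide is acid-labile.
- Comparison: the chosen route pays for its harder lactonisation with an epoxidation that is directed by the C5 hydroxyl and blind to C8=C9.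

Key step: step 19

## Route

Step 1
Reactants: 1 (R)-carvone
Product: 2 (R)-10-chlorocarvone [(5R)-5-(3-chloroprop-1-en-2-yl)-2-methylcyclohex-2-en-1-one]
Conditions: Ca(OCl)2, solid CO2, CH2Cl2/H2O, 0 °C
Reagents that add atoms: calcium hypochlorite, [Ca+2].[O-]Cl.[O-]Cl
Why: Ene-type allylic chlorination of the 1,1-disubstituted alkene by hypochlorous acid; the electron-poor enone alkene should not react and the stereocentre is not involved, so C16 is functionalised before any other alkene is present.

Step 2
Reactants: 2 (R)-10-chlorocarvone
Product: 3 (R)-10-(pivaloyloxy)carvone [2-[(1R)-4-methyl-5-oxocyclohex-3-en-1-yl]prop-2-en-1-yl pivalate]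
Conditions: CsOPiv, DMF, 40 °C
Reagents that add atoms: cesium pivalate, [Cs+].[O-]C(=O)C(C)(C)C
Why: SN2 displacement of the allylic chloride (SN2′ attack gives the same product because the allyl unit is symmetric); the pivalate should survive all steps up to the hydride step 14, which removes it.

Step 3
Reactants: 3 (R)-10-(pivaloyloxy)carvone
Product: 4 trans-epoxy ketone [2-[(1R,4R,6R)-1-methyl-2-oxo-7-oxabicyclo[4.1.0]heptan-4-yl]prop-2-en-1-yl pivalate]
Conditions: 30% H2O2, NaOH (cat.), MeOH, 0 °C
Reagents that add atoms: hydrogen peroxide, OO
Why: Weitz–Scheffer nucleophilic epoxidation of the enone only; attack anti to the ring side chain should give the trans epoxide, and both epoxide centres are removed in step 4 in any case.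

Step 4
Reactants: 4 trans-epoxy ketone
Product: 6 ynal [(3S)-2-methylidene-3-(2-oxoethyl)hept-5-yn-1-yl pivalate], via tosylhydrazone 5 (not isolated)
Conditions: TsNHNH2 (1.0 equiv), AcOH/CH2Cl2, −20 °C to rt
Reagents that add atoms: none
Why: Eschenmoser–Tanabe fragmentation: the epoxy-ketone tosylhydrazone breaks down with loss of N2 and sulfinate to the C3≡C4 methyl alkyne and the C13 aldehyde; the stereocentre (C1) lies outside the reacting atoms.

Step 5
Reactants: 6 ynal
Product: 7 alkyne dioxolane [(3S)-3-(1,3-dioxolan-2-ylmethyl)-2-methylidenehept-5-yn-1-yl pivalate]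
Conditions: HOCH2CH2OH, pyridinium p-toluenesulfonate (cat.), benzene, reflux (Dean–Stark)
Reagents that add atoms: ethylene glycol, OCCO
Why: Acid-catalysed acetalisation protects the C13 aldehyde for the organometallic and hydride steps; ester and alkyne are inert.

Step 6
Reactants: 7 alkyne dioxolane
Product: 9 (E)-alkenyl iodide [(3S,5E)-3-(1,3-dioxolan-2-ylmethyl)-6-iodo-2-methylidenehept-5-en-1-yl pivalate], via alkenylzirconocene chloride 8 (not isolated)
Conditions: Cp2Zr(H)Cl (2 equiv), THF, rt to 40 °C; then I2, 0 °C
Reagents that add atoms: iodine, II
Why: syn-Hydrozirconation of the internal alkyne; with excess reagent zirconium should settle on the less hindered carbon next to the methyl group (C4), and iodinolysis with retention gives the (E)-2-iodoalkene. The internal alkyne should react ahead of the hindered 1,1-disubstituted alkene.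

Step 7
Reactants: 10 1,5-dimethylcycloocta-1,5-diene
Product: 11 (4Z)-4-methyl-8-oxonon-4-enal
Conditions: O3 (0.5 equiv), CH2Cl2/MeOH, −78 °C; then Me2S, rt
Reagents that add atoms: ozone, [O-][O+]=O
Why: Ozonolysis of one of the two equivalent trisubstituted ring alkenes with substoichiometric ozone and reductive work-up; the remaining alkene (C8=C9) keeps the Z geometry of the eight-membered ring.

Step 8
Reactants: 9 (E)-alkenyl iodide, 11 (4Z)-4-methyl-8-oxonon-4-enal
Product: 12 C5 allylic alcohol (3E,8Z; C5 epimers; C12 ketone; C13 dioxolane; C16 pivalate)
Conditions: CrCl2 (5 equiv), NiCl2 (2 mol%), DMSO, rt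
Reagents that add atoms: none
Why: Nozaki–Hiyama–Kishi coupling: the alkenylchromium adds to the aldehyde only and keeps the alkene geometry, so the C4–C5 bond forms beside a free methyl ketone, an ester and an acetal. C5 is not controlled here and is reset in steps 9 and 11.

Step 9
Reactants: 12 C5 allylic alcohol
Product: 13 (3E,8Z)-enone (C5 ketone; C12 ketone)
Conditions: Dess–Martin periodinane, NaHCO3, CH2Cl2, 0 °C to rt
Reagents that add atoms: none
Why: Dess–Martin oxidation removes the uncontrolled C5 centre and gives the α-methyl (E)-enone needed for catalyst-controlled reduction.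

Step 10
Reactants: 13 (3E,8Z)-enone
Product: 14 enone with C12 dioxolane
Conditions: Me3SiOCH2CH2OSiMe3, Me3SiOTf (cat.), CH2Cl2, −78 °C
Reagents that add atoms: 1,2-bis(trimethylsilyloxy)ethane, C[Si](C)(C)OCCO[Si](C)(C)C
Why: Noyori ketalisation: the saturated methyl ketone should react at low temperature while the conjugated, α-branched enone does not. The ketal is needed because steps 11 and 14 would otherwise reduce C12.

Step 11
Reactants: 14 enone with C12 dioxolane
Product: 15 (5R)-allylic alcohol (3E,8Z)
Conditions: (S)-2-methyl-CBS-oxazaborolidine (0.5 equiv), catecholborane, toluene, −78 °C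
Reagents that add atoms: none
Why: Corey–Bakshi–Shibata reduction: the alkenyl side acts as the large group, so the (S)-catalyst should deliver hydride to give the 5R alcohol. Catecholborane does not hydroborate the alkenes at this temperature.

Step 12
Reactants: 15 (5R)-allylic alcohol
Product: 16 (3R,4R,5R)-3,4-epoxy-5-ol
Conditions: Ti(OiPr)4, D-(−)-diisopropyl tartrate, t-BuOOH, 4 Å sieves, CH2Cl2, −20 °C
Reagents that add atoms: tert-butyl hydroperoxide, CC(C)(C)OO
Why: Sharpless epoxidation in the matched sense for the 5R alcohol: oxygen goes only to the allylic C3=C4 alkene and should give the erythro epoxy alcohol, with the C4 oxygen anti to the C5 oxygen along C3–C6 (4S,5R after step 14). Any 5S alcohol is mismatched, reacts slowly and is left behind.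

Step 13
Reactants: 16 (3R,4R,5R)-3,4-epoxy-5-ol
Product: 17 C5 triethylsilyl ether of 16
Conditions: Et3SiCl, imidazole, DMF, 0 °C to rt
Reagents that add atoms: chlorotriethylsilane, CC[Si](Cl)(CC)CC
Why: Silylation leaves the later C4 hydroxyl as the only free alcohol for lactonisation; the triethylsilyl group is chosen because it leaves together with the acetals in step 18.

Step 14
Reactants: 17 C5 triethylsilyl ether
Product: 18 (4S,5R)-C4,C16-diol (C5 silyl ether)
Conditions: LiBHEt3 (5 equiv), THF, 0 °C to rt
Reagents that add atoms: none
Why: SN2 hydride opening at the less substituted epoxide carbon C3 gives the tertiary C4 alcohol with its C–O bond and configuration untouched; the same reagent cleaves the pivalate to the C16 allylic alcohol.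

Step 15
Reactants: 18 (4S,5R)-C4,C16-diol
Product: 20 hydroxy acid (C16 acrylic acid; C4 tertiary OH), via enal 19 (not isolated)
Conditions: Dess–Martin periodinane, NaHCO3, CH2Cl2; then NaClO2, NaH2PO4, 2-methylbut-2-ene, t-BuOH/H2O
Reagents that add atoms: sodium chlorite, [Na+].[O-]Cl=O
Why: Dess–Martin oxidation touches only the primary allylic alcohol (the C4 hydroxyl is tertiary), and Pinnick oxidation with a chlorine scavenger takes the enal to the acid without harming the alkenes.

Step 16
Reactants: 20 hydroxy acid
Product: 22 α-methylene seven-membered lactone (C5 silyl ether; C12 and C13 dioxolanes), via mixed anhydride 21 (not isolated)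
Conditions: 2,4,6-Cl3C6H2COCl, Et3N, THF, rt; then slow addition to DMAP, toluene, 80 °C (1 mM)
Reagents that add atoms: none
Why: Yamaguchi lactonisation: the acylpyridinium formed from the mixed anhydride is attacked by the only free hydroxyl (C4) to close the seven-membered ring, helped by the fully substituted C4, the branch at C1 and the sp2 C15. No stereocentre is formed or touched.

Step 17
Reactants: 22 α-methylene lactone, 23 dimethylamine
Product: 24 β-dimethylamino lactone (15R drawn)
Conditions: Me2NH (2 M in THF, excess), THF, rt
Reagents that add atoms: none
Why: Aza-Michael addition to the s-cis-locked acrylate; it removes the radical acceptor before the reductive step, and the hindered tertiary-alkyl ester should resist aminolysis. C15 may form as either epimer without consequence.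

Step 18
Reactants: 24 β-dimethylamino lactone
Product: 25 seco keto-aldehyde lactone (C13 aldehyde; C12 methyl ketone; free C5 OH)
Conditions: 1 M HCl, THF, rt; then NaHCO3
Reagents that add atoms: water, O
Why: Acid hydrolysis removes both dioxolanes and the silyl ether in one operation; the amine is protonated meanwhile, which guards against retro-Michael loss, and the tertiary lactone is deactivated towards ionisation by the neighbouring C5 oxygen.

Step 19
Reactants: 25 seco keto-aldehyde lactone
Product: 26 amine-masked target (12R,13S diol in the 14-membered ring)
Conditions: SmI2 (4 equiv, 0.1 M in THF), THF, rt, 25 added over 8 h (2 mM final); then aq. NaHCO3/Na2S2O3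
Reagents that add atoms: none
Why: SmI2 transfers one electron to the aldehyde, the more easily reduced carbonyl, to give a ketyl bound to trivalent samarium; this couples at carbon with the samarium-coordinated C12 ketone as a second equivalent delivers the second electron, and work-up protonates the diolate (intramolecular pinacol coupling). The closest known reaction type is the reductive cyclisation of keto aldehydes to cyclic 1,2-diols by SmI2 or low-valent titanium, which extends to macrocyclic rings. The 14-membered carbocycle closes by attack of C13 on the carbonyl carbon C12 with both oxygens left outside the ring (exo mode); slow addition at millimolar concentration, the Z-alkene and the lactone, which remove rotors from the chain, should favour this over intermolecular coupling. C12 is set relative to C13 by binding of both oxygens to one samarium, which holds the O–C–C–O unit synclinal; with both chain ends leaving this chelate on the same side the diol is cis on the ring (12R,13S). C13 is set relative to C1 by 1,3-induction across C14 and by the fold of the lactone-bearing chain, which is the weakest control element of the route. The step needs chemoselectivity for the two carbonyls: the lactone is not reduced by SmI2 in THF without additives, and with C17 saturated as the amine adduct no five-membered ketyl–alkene closure from C13 is available.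

Step 20
Reactants: 26 amine-masked target
Product: 28 CNP0263298.4 (target), via trimethylammonium iodide 27 (not isolated)
Conditions: MeI (excess), THF/MeOH, rt; then aq. NaHCO3, EtOAc, rt
Reagents that add atoms: none
Why: Exhaustive N-methylation followed by E1cB elimination of trimethylamine from the β-ammonium lactone restores the C15=C17 alkene. Only C15 carries a hydrogen β to nitrogen, so no regioisomer can form, and the hydroxyls are not alkylated by MeI without base.

## Compound list

1 | (R)-carvone | CC1=CC[C@H](CC1=O)C(C)=C | starting material
2 | (R)-10-chlorocarvone | CC1=CC[C@H](CC1=O)C(CCl)=C | intermediate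
3 | (R)-10-(pivaloyloxy)carvone | CC1=CC[C@H](CC1=O)C(COC(=O)C(C)(C)C)=C | intermediate
4 | trans-epoxy ketone, (1R,4R,6R) | C[C@]12C(=O)C[C@H](C(COC(=O)C(C)(C)C)=C)C[C@H]1O2 | intermediate
5 | tosylhydrazone of 4 (not isolated) | C[C@]12C(=NNS(=O)(=O)c3ccc(C)cc3)C[C@H](C(COC(=O)C(C)(C)C)=C)C[C@H]1O2 | intermediate
6 | (3S)-2-methylidene-3-(2-oxoethyl)hept-5-yn-1-yl pivalate | CC#CC[C@@H](CC=O)C(COC(=O)C(C)(C)C)=C | intermediate
7 | (3S)-3-(1,3-dioxolan-2-ylmethyl)-2-methylidenehept-5-yn-1-yl pivalate | CC#CC[C@@H](CC1OCCO1)C(COC(=O)C(C)(C)C)=C | intermediate
8 | (E)-alkenylzirconocene chloride, Zr on C4 (not isolated) | C/C(=C\C[C@@H](CC1OCCO1)C(COC(=O)C(C)(C)C)=C)[Zr](Cl)(C1C=CC=C1)C1C=CC=C1 | intermediate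
9 | (3S,5E)-3-(1,3-dioxolan-2-ylmethyl)-6-iodo-2-methylidenehept-5-en-1-yl pivalate | C/C(I)=C\C[C@@H](CC1OCCO1)C(COC(=O)C(C)(C)C)=C | intermediate
10 | (1Z,5Z)-1,5-dimethylcycloocta-1,5-diene | C/C1=C/CC/C(C)=C\CC1 | starting material
11 | (4Z)-4-methyl-8-oxonon-4-enal | CC(=O)CC/C=C(/C)CCC=O | intermediate
12 | C5 allylic alcohol, 3E,8Z, C5 epimer mixture (C12 ketone, C13 dioxolane, C16 pivalate) | CC(=O)CC/C=C(/C)CCC(O)/C(C)=C/C[C@@H](CC1OCCO1)C(COC(=O)C(C)(C)C)=C | intermediate
13 | (3E,8Z)-5,12-diketone (enone) | CC(=O)CC/C=C(/C)CCC(=O)/C(C)=C/C[C@@H](CC1OCCO1)C(COC(=O)C(C)(C)C)=C | intermediate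
14 | enone with C12 dioxolane | CC1(CC/C=C(/C)CCC(=O)/C(C)=C/C[C@@H](CC2OCCO2)C(COC(=O)C(C)(C)C)=C)OCCO1 | intermediate
15 | (5R)-allylic alcohol, 3E,8Z | CC1(CC/C=C(/C)CC[C@@H](O)/C(C)=C/C[C@@H](CC2OCCO2)C(COC(=O)C(C)(C)C)=C)OCCO1 | intermediate
16 | (3R,4R,5R)-3,4-epoxy-5-ol | CC1(CC/C=C(/C)CC[C@@H](O)[C@@]2(C)O[C@@H]2C[C@@H](CC3OCCO3)C(COC(=O)C(C)(C)C)=C)OCCO1 | intermediate
17 | C5 triethylsilyl ether of 16 | CC1(CC/C=C(/C)CC[C@@H](O[Si](CC)(CC)CC)[C@@]2(C)O[C@@H]2C[C@@H](CC3OCCO3)C(COC(=O)C(C)(C)C)=C)OCCO1 | intermediate
18 | (4S,5R)-C4,C16-diol, C5 silyl ether | CC1(CC/C=C(/C)CC[C@@H](O[Si](CC)(CC)CC)[C@@](C)(O)CC[C@@H](CC2OCCO2)C(CO)=C)OCCO1 | intermediate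
19 | C16 enal (not isolated) | CC1(CC/C=C(/C)CC[C@@H](O[Si](CC)(CC)CC)[C@@](C)(O)CC[C@@H](CC2OCCO2)C(C=O)=C)OCCO1 | intermediate
20 | hydroxy acid (C16 acid, C4 OH) | CC1(CC/C=C(/C)CC[C@@H](O[Si](CC)(CC)CC)[C@@](C)(O)CC[C@@H](CC2OCCO2)C(C(=O)O)=C)OCCO1 | intermediate
21 | mixed 2,4,6-trichlorobenzoic anhydride of 20 (not isolated) | CC1(CC/C=C(/C)CC[C@@H](O[Si](CC)(CC)CC)[C@@](C)(O)CC[C@@H](CC2OCCO2)C(C(=O)OC(=O)c2c(Cl)cc(Cl)cc2Cl)=C)OCCO1 | intermediate
22 | α-methylene seven-membered lactone (1S,4S,5R; C5 silyl ether; two dioxolanes) | C=C1C(=O)O[C@@](C)(CC[C@H]1CC2OCCO2)[C@H](O[Si](CC)(CC)CC)CC/C(C)=C\CCC3(C)OCCO3 | intermediate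
23 | dimethylamine | CNC | starting material
24 | β-dimethylamino lactone (15R drawn; silyl ether; two dioxolanes) | CN(C)C[C@@H]1C(=O)O[C@@](C)(CC[C@H]1CC2OCCO2)[C@H](O[Si](CC)(CC)CC)CC/C(C)=C\CCC3(C)OCCO3 | intermediate
25 | seco keto-aldehyde lactone, amine-masked | CN(C)C[C@@H]1C(=O)O[C@@](C)(CC[C@H]1CC=O)[C@H](O)CC/C(C)=C\CCC(C)=O | intermediate
26 | amine-masked target (1S,4S,5R,12R,13S,8Z) | CN(C)C[C@@H]1C(=O)O[C@@]2(C)CC[C@H]1C[C@H](O)[C@](C)(O)CC/C=C(/C)CC[C@H]2O | intermediate
27 | trimethylammonium iodide of 26 (not isolated) | C[N+](C)(C)C[C@@H]1C(=O)O[C@@]2(C)CC[C@H]1C[C@H](O)[C@](C)(O)CC/C=C(/C)CC[C@H]2O.[I-] | intermediate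
28 | CNP0263298.4 | C=C1C(=O)O[C@@]2(C)CC[C@H]1C[C@H](O)[C@](C)(O)CC/C=C(/C)CC[C@H]2O | target

## Step count and least certain steps

Total step count: 20. Longest linear sequence: 19 (steps 1–6 and 8–20); step 7 is a one-step side branch.

**Step 19 (key step).** The most likely failures are intermolecular coupling or plain reduction of the aldehyde outrunning ring closure, and poor facial selectivity at C13 (and with it the C12/C13 pairing), because only the chain fold and a remote centre steer the closing carbons. Fallback: setting out from 25, the C5 hydroxyl is silylated (Et3SiCl, imidazole) to the C5 triethylsilyl ether F1. The ring is then closed on a low-valent titanium surface (TiCl3, Zn–Cu couple, DME, slow addition), which binds both carbonyl oxygens before the C–C bond forms, without asking for selectivity at C13. This gives the 13-epimeric diol F2 and/or the wanted diol silyl ether F4. F2 is oxidised at its only oxidisable hydroxyl (C13; SO3·pyridine, DMSO, iPr2NEt) to the α-ketol F3. F3 is reduced with Zn(BH4)2 under chelation by the C12 hydroxyl, hydride entering past the C20 methyl group, to F4. Dilute aqueous HCl then removes the silyl group and the route is rejoined at 26.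

**Step 16.** The most likely failure is slow acylation of the hindered tertiary C4 hydroxyl, flanked by the silyloxy-bearing C5, so that oligomerisation or decay of the activated acid takes over. Fallback: setting out from 20, the acid is converted into the pentafluorophenyl ester F5 (C6F5OH, carbodiimide). The tertiary alcohol is then deprotonated (KN(SiMe3)2, THF, high dilution), so that ring closure is driven by a strong alkoxide nucleophile and not by a more reactive acyl donor. The route is rejoined at 22.

**Step 6.** The most likely failures are incomplete migration of zirconium to C4, giving the regioisomeric iodide, and competing hydrozirconation of the 1,1-disubstituted alkene by the excess reagent needed for that migration. Fallback: setting out from 7, platinum-catalysed syn-hydrosilylation (Et3SiH, Pt2[(CH2=CHSiMe2)2O]3, P(t-Bu)3), which does not touch the alkene or the ester, gives the (E)-alkenylsilane F6. F6 can be freed from its regioisomer and is converted with retention into 9 by iododesilylation (N-iodosuccinimide, hexafluoroisopropanol).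

**Step 18.** The most likely failures are loss of dimethylamine by retro-Michael reaction or ionisation of the tertiary lactone C–O bond during the prolonged acid treatment that the aldehyde dioxolane needs. Fallback: setting out from 22, the order is reversed. The acetals and the silyl ether are hydrolysed first on the amine-free lactone (aq. HCl, THF), giving the methylene keto-aldehyde F7. Dimethylamine (23) is then added at 0 °C with a short reaction time, which leads directly to 25.

## Further compounds

F1 | step 19 | C5 triethylsilyl ether of 25 | CN(C)C[C@@H]1C(=O)O[C@@](C)(CC[C@H]1CC=O)[C@H](O[Si](CC)(CC)CC)CC/C(C)=C\CCC(C)=O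
F2 | step 19 | 13-epimeric macrocyclic diol, C5 silyl ether (12R,13R) | CN(C)C[C@@H]1C(=O)O[C@@]2(C)CC[C@H]1C[C@@H](O)[C@](C)(O)CC/C=C(/C)CC[C@H]2O[Si](CC)(CC)CC
F3 | step 19 | macrocyclic 12-hydroxy-13-ketone, C5 silyl ether | CN(C)C[C@@H]1C(=O)O[C@@]2(C)CC[C@H]1CC(=O)[C@](C)(O)CC/C=C(/C)CC[C@H]2O[Si](CC)(CC)CC
F4 | step 19 | macrocyclic (12R,13S)-diol, C5 silyl ether | CN(C)C[C@@H]1C(=O)O[C@@]2(C)CC[C@H]1C[C@H](O)[C@](C)(O)CC/C=C(/C)CC[C@H]2O[Si](CC)(CC)CC
F5 | step 16 | pentafluorophenyl ester of 20 | CC1(CC/C=C(/C)CC[C@@H](O[Si](CC)(CC)CC)[C@@](C)(O)CC[C@@H](CC2OCCO2)C(C(=O)Oc2c(F)c(F)c(F)c(F)c2F)=C)OCCO1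
F6 | step 6 | (E)-alkenyltriethylsilane, Si on C4 | C/C(=C\C[C@@H](CC1OCCO1)C(COC(=O)C(C)(C)C)=C)[Si](CC)(CC)CC
F7 | step 18 | α-methylene seco keto-aldehyde lactone, free C5 OH | C=C1C(=O)O[C@@](C)(CC[C@H]1CC=O)[C@H](O)CC/C(C)=C\CCC(C)=O
A1 | alternative 1 | silyl-protected 13-keto target | C=C1C(=O)O[C@@]2(C)CC[C@H]1CC(=O)[C@](C)(O[Si](CC)(CC)CC)CC/C=C(/C)CC[C@H]2O[Si](C)(C)C(C)(C)C
A2 | alternative 1 | macrocyclic C4 acrylate with C13 enone (C14=C1) | C=CC(=O)O[C@@]1(C)CC/C=C/C(=O)[C@](C)(O[Si](CC)(CC)CC)CC/C=C(/C)CC[C@H]1O[Si](C)(C)C(C)(C)C
A3 | alternative 2 | macrocyclic C5 allylic alcohol with exocyclic C4=C18 | C=C1CC[C@H](C(=C)CO[Si](C)(C)C(C)(C)C)C[C@@H]2OC(C)(C)O[C@]2(C)CC/C=C(/C)CC[C@H]1O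
A4 | alternative 2 | open-chain C4 enol triflate C5 aldehyde | C=C(OS(=O)(=O)C(F)(F)F)CC[C@H](C(=C)CO[Si](C)(C)C(C)(C)C)C[C@@H]1OC(C)(C)O[C@]1(C)CC/C=C(/C)CCC=O
A5 | alternative 3 | target as its C12/C13 acetonide | C=C1C(=O)O[C@@]2(C)CC[C@H]1C[C@@H]3OC(C)(C)O[C@]3(C)CC/C=C(/C)CC[C@H]2O
A6 | alternative 3 | macrocyclic trans-4,5-epoxy C16 acid, C12/C13 acetonide | C=C(C(=O)O)[C@H]1CC[C@@]2(C)O[C@@H]2CC/C(C)=C\CC[C@@]3(C)OC(C)(C)O[C@H]3C1
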